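## Retrosynthetic overview
1. The last operations are hydrogenolysis of three O-benzyl groups and 3-O-methylation. The 3-oxygen is placed on a 5,7,4'-tri-O-benzyl-6,8,2',5'-tetramethoxyflavone.
2. Ring C is the only ring that is built. It is closed last (O1–C2) by oxidative cyclisation of a 2'-hydroxychalcone.
3. The key C–C bond (future C2–C3) comes from a Claisen–Schmidt aldol condensation of a ring A acetophenone with a ring B benzaldehyde.
4. Ring A is bought as 2,4,6-trihydroxyacetophenone, then selectively dibenzylated, dibrominated and doubly methoxylated under copper catalysis.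
5. Ring B is bought as 2,5-dimethoxybenzaldehyde, then taken through Baeyer–Villiger oxidation to the phenol, benzylation and Vilsmeier–Haack formylation.

Assumption: the target SMILES contains no stereocentre and no stereogenic double bond, so the compound is achiral and there is no enantiomer to select. The stereocentres in three transient intermediates are racemic and are erased again.

## Route

Step 1
Reactants: 1 2,5-dimethoxybenzaldehyde
Product: 3 2,5-dimethoxyphenol, via 2,5-dimethoxyphenyl formate 2 (not isolated)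
Conditions: mCPBA (1.3 equiv), CH2Cl2, 0 °C to rt, 16 h; aq NaHCO3 wash; then MeOH, K2CO3 (0.1 equiv), rt, 1 h
Reagents that add atoms: mCPBA OOC(=O)c1cccc(Cl)c1
Why: Baeyer–Villiger oxidation, in which the electron-rich aryl group migrates after peracid addition to the aldehyde to give formate 2, and base-catalysed methanolysis then frees the phenol.

Step 2
Reactants: 3 2,5-dimethoxyphenol
Product: 4 2-(benzyloxy)-1,4-dimethoxybenzene
Conditions: BnBr (1.1 equiv), K2CO3 (1.5 equiv), DMF, 60 °C, 4 h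
Reagents that add atoms: benzyl bromide BrCc1ccccc1
Why: Williamson ether synthesis on the only acidic OH, placing a group that survives base, iodine and dioxirane and leaves by hydrogenolysis at the end.

Step 3
Reactants: 4 2-(benzyloxy)-1,4-dimethoxybenzene
Product: 6 4-(benzyloxy)-2,5-dimethoxybenzaldehyde, via aryl iminium chloride 5 (not isolated)
Conditions: POCl3 (1.5 equiv), DMF, 0 °C then 80 °C, 3 h; then ice-water
Reagents that add atoms: DMF CN(C)C=O (formyl carbon); water O (carbonyl oxygen)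
Why: Vilsmeier–Haack formylation, which attacks the 1,2,4-trialkoxybenzene at the one position that is para to OBn and ortho to OMe and not flanked on both sides, and water hydrolyses iminium 5 to the aldehyde.

Step 4
Reactants: 7 2,4,6-trihydroxyacetophenone (dried)
Product: 8 1-[2,4-bis(benzyloxy)-6-hydroxyphenyl]ethan-1-one
Conditions: BnBr (2.1 equiv), K2CO3 (2.3 equiv), DMF, rt to 50 °C, 6 h
Reagents that add atoms: benzyl bromide BrCc1ccccc1
Why: Selective Williamson etherification, in which the para OH and one of the two equivalent ortho OH groups react while the last OH is held in a hydrogen bond to the ketone and does not react with the limited BnBr.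

Step 5
Reactants: 8 1-[2,4-bis(benzyloxy)-6-hydroxyphenyl]ethan-1-one
Product: 9 1-[2,4-bis(benzyloxy)-3,5-dibromo-6-hydroxyphenyl]ethan-1-one
Conditions: NBS (2.05 equiv), CH2Cl2, 0 °C to rt, dark, 2 h
Reagents that add atoms: N-bromosuccinimide O=C1CCC(=O)N1Br
Why: Electrophilic aromatic bromination, in which the only two free positions of the phloroglucinol-type ring are each activated by three oxygens and react far faster than the acetyl methyl or the benzyl groups.

Step 6
Reactants: 9 1-[2,4-bis(benzyloxy)-3,5-dibromo-6-hydroxyphenyl]ethan-1-one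
Product: 10 1-[2,4-bis(benzyloxy)-6-hydroxy-3,5-dimethoxyphenyl]ethan-1-one
Conditions: NaOMe (10 equiv, 5.4 M in MeOH), CuBr (0.4 equiv), DMF, 110 °C, N2, 6 h; then 1 M HCl
Reagents that add atoms: sodium methoxide C[O-].[Na+]
Why: Ullmann-type C–O coupling, in which methoxide on monovalent copper replaces both aryl bromides as it does in other bromides flanked by oxygen (5-bromovanillin, 6,8-dibromochrysin), while the benzyl ethers, the phenoxide and the ketone tolerate NaOMe.

Step 7
Reactants: 10 1-[2,4-bis(benzyloxy)-6-hydroxy-3,5-dimethoxyphenyl]ethan-1-one; 6 4-(benzyloxy)-2,5-dimethoxybenzaldehyde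
Product: 12 (E)-1-[2,4-bis(benzyloxy)-6-hydroxy-3,5-dimethoxyphenyl]-3-[4-(benzyloxy)-2,5-dimethoxyphenyl]prop-2-en-1-one, via aldol adduct 11 (not isolated)
Conditions: KOH (10 equiv, 50% aq), EtOH/THF (2:1), rt, 48 h; then cold 1 M HCl
Reagents that add atoms: none
Why: Claisen–Schmidt crossed aldol condensation, in which the enolised methyl ketone 10 adds to the non-enolisable aldehyde 6 to give racemic aldol 11, and E1cB loss of water leaves only the conjugated E-enone, so no stereocentre remains.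

Step 8
Reactants: 12 the (E)-chalcone
Product: 14 5,7-bis(benzyloxy)-2-[4-(benzyloxy)-2,5-dimethoxyphenyl]-6,8-dimethoxy-4H-chromen-4-one, via racemic flavanone 13 (not isolated)
Conditions: I2 (0.1 equiv), DMSO, 120 °C, 3 h; then aq Na2S2O3
Reagents that add atoms: none
Why: Oxidative cyclisation, in which oxa-Michael addition of the 2'-phenol closes ring C to flavanone 13 and the I2/DMSO couple dehydrogenates it to the flavone with DMSO as terminal oxidant, erasing the C2 stereocentre.

Step 9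
Reactants: 14 the tribenzyl flavone
Product: 16 5,7-bis(benzyloxy)-2-[4-(benzyloxy)-2,5-dimethoxyphenyl]-3-hydroxy-6,8-dimethoxy-4H-chromen-4-one, via flavone 2,3-epoxide 15 (not isolated)
Conditions: DMDO (3 equiv, ca. 0.07 M in acetone), CH2Cl2, 0 °C to rt, 12 h; concentrate; then p-TsOH·H2O (0.1 equiv), CH2Cl2, rt, 1 h
Reagents that add atoms: dimethyldioxirane CC1(C)OO1
Why: Dioxirane epoxidation of the enol-ether-like C2=C3 bond followed by acid-catalysed epoxide opening and loss of H-3, which rearomatises the pyrone to the flavonol and removes both racemic centres of 15.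

Step 10
Reactants: 16 the tribenzyl flavonol
Product: 17 5,7-bis(benzyloxy)-2-[4-(benzyloxy)-2,5-dimethoxyphenyl]-3,6,8-trimethoxy-4H-chromen-4-one
Conditions: MeI (2 equiv), K2CO3 (2 equiv), acetone, reflux, 6 h
Reagents that add atoms: methyl iodide CI
Why: Williamson O-methylation, which is unambiguous because the acidic 3-OH is the only free hydroxyl in 16.

Step 11
Reactants: 17 the tribenzyl 3-methoxyflavone
Product: 18 5,7-dihydroxy-2-(4-hydroxy-2,5-dimethoxyphenyl)-3,6,8-trimethoxy-4H-chromen-4-one (target)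
Conditions: H2 (1 atm), 10% Pd/C, EtOAc/MeOH (1:1), rt, 6 h
Reagents that add atoms: none
Why: Catalytic hydrogenolysis cleaves the three benzylic C–O bonds under neutral conditions that leave the five methyl ethers and the tetrasubstituted C2=C3 bond of the pyrone intact.

## Compound list
1 | 2,5-dimethoxybenzaldehyde | COc1ccc(OC)c(C=O)c1 | starting material
2 | 2,5-dimethoxyphenyl formate (not isolated) | COc1ccc(OC)c(OC=O)c1 | intermediate
3 | 2,5-dimethoxyphenol | COc1ccc(OC)c(O)c1 | intermediate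
4 | 2-(benzyloxy)-1,4-dimethoxybenzene | COc1ccc(OC)c(OCc2ccccc2)c1 | intermediate
5 | [4-(benzyloxy)-2,5-dimethoxybenzylidene]dimethyliminium chloride (not isolated) | C[N+](C)=Cc1cc(OC)c(OCc2ccccc2)cc1OC.[Cl-] | intermediate
6 | 4-(benzyloxy)-2,5-dimethoxybenzaldehyde | COc1cc(C=O)c(OC)cc1OCc1ccccc1 | intermediate
7 | 2,4,6-trihydroxyacetophenone | CC(=O)c1c(O)cc(O)cc1O | starting material
8 | 1-[2,4-bis(benzyloxy)-6-hydroxyphenyl]ethan-1-one | CC(=O)c1c(O)cc(OCc2ccccc2)cc1OCc1ccccc1 | intermediate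
9 | 1-[2,4-bis(benzyloxy)-3,5-dibromo-6-hydroxyphenyl]ethan-1-one | CC(=O)c1c(O)c(Br)c(OCc2ccccc2)c(Br)c1OCc1ccccc1 | intermediate
10 | 1-[2,4-bis(benzyloxy)-6-hydroxy-3,5-dimethoxyphenyl]ethan-1-one | CC(=O)c1c(O)c(OC)c(OCc2ccccc2)c(OC)c1OCc1ccccc1 | intermediate
11 | racemic 1-[2,4-bis(benzyloxy)-6-hydroxy-3,5-dimethoxyphenyl]-3-[4-(benzyloxy)-2,5-dimethoxyphenyl]-3-hydroxypropan-1-one (aldol adduct, not isolated) | COc1cc(C(O)CC(=O)c2c(O)c(OC)c(OCc3ccccc3)c(OC)c2OCc2ccccc2)c(OC)cc1OCc1ccccc1 | intermediate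
12 | (E)-1-[2,4-bis(benzyloxy)-6-hydroxy-3,5-dimethoxyphenyl]-3-[4-(benzyloxy)-2,5-dimethoxyphenyl]prop-2-en-1-one | COc1cc(/C=C/C(=O)c2c(O)c(OC)c(OCc3ccccc3)c(OC)c2OCc2ccccc2)c(OC)cc1OCc1ccccc1 | intermediate
13 | racemic 5,7-bis(benzyloxy)-2-[4-(benzyloxy)-2,5-dimethoxyphenyl]-6,8-dimethoxychroman-4-one (flavanone, not isolated) | COc1cc(C2CC(=O)c3c(OCc4ccccc4)c(OC)c(OCc4ccccc4)c(OC)c3O2)c(OC)cc1OCc1ccccc1 | intermediate
14 | 5,7-bis(benzyloxy)-2-[4-(benzyloxy)-2,5-dimethoxyphenyl]-6,8-dimethoxy-4H-chromen-4-one | COc1cc(-c2cc(=O)c3c(OCc4ccccc4)c(OC)c(OCc4ccccc4)c(OC)c3o2)c(OC)cc1OCc1ccccc1 | intermediate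
15 | racemic 2,3-epoxide of 14 (cis-fused oxirane across C2–C3, not isolated) | COc1cc(C23OC2C(=O)c5c(OCc4ccccc4)c(OC)c(OCc4ccccc4)c(OC)c5O3)c(OC)cc1OCc1ccccc1 | intermediate
16 | 5,7-bis(benzyloxy)-2-[4-(benzyloxy)-2,5-dimethoxyphenyl]-3-hydroxy-6,8-dimethoxy-4H-chromen-4-one | COc1cc(-c2oc3c(OC)c(OCc4ccccc4)c(OC)c(OCc4ccccc4)c3c(=O)c2O)c(OC)cc1OCc1ccccc1 | intermediate
17 | 5,7-bis(benzyloxy)-2-[4-(benzyloxy)-2,5-dimethoxyphenyl]-3,6,8-trimethoxy-4H-chromen-4-one | COc1cc(-c2oc3c(OC)c(OCc4ccccc4)c(OC)c(OCc4ccccc4)c3c(=O)c2OC)c(OC)cc1OCc1ccccc1 | intermediate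
18 | 5,7,4'-trihydroxy-3,6,8,2',5'-pentamethoxyflavone (achiral) | COc1cc(-c2oc3c(OC)c(O)c(OC)c(O)c3c(=O)c2OC)c(OC)cc1O | target

## Step count
- Total step count: 11.
- Longest linear sequence: 8 steps. This holds both for 7 through steps 4, 5, 6, 7, 8, 9, 10, 11 and for 1 through steps 1, 2, 3, 7, 8, 9, 10, 11.

## Three steps most likely to fail

**Step 6 (double methoxylation).** The risks are hydrodebromination and incomplete exchange at the bromide that sits between two benzyloxy groups. The fallback brings in the two oxygens by Baeyer–Villiger oxidation rather than by C–O coupling. It sets out from 7 and comes back at 10. Compound 7 is C-acetylated (Ac2O, BF3·OEt2, 90 °C) to 2,4-diacetylphloroglucinol F1. Perbenzylation (BnBr, K2CO3, DMF, 70 °C) gives 1,1'-[2,4,6-tris(benzyloxy)-1,3-phenylene]diethanone F2. Both twisted, unchelated acetyl groups are oxidised (mCPBA, cat. CF3CO2H, CH2Cl2, rt) to 2,4,6-tris(benzyloxy)-1,3-phenylene diacetate F3. Methanolysis (K2CO3, MeOH, N2) gives 2,4,6-tris(benzyloxy)benzene-1,3-diol F4. MeI/K2CO3 in DMF then gives 1,3,5-tris(benzyloxy)-2,4-dimethoxybenzene F5. The single free ring position is acetylated (AcOH, (CF3CO)2O, cat. H3PO4, rt) to 1-[2,4,6-tris(benzyloxy)-3,5-dimethoxyphenyl]ethan-1-one F6. BCl3 (1.0 equiv, CH2Cl2, −78 °C) removes one of the two equivalent ortho benzyl groups by chelation to the ketone and delivers 10.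

**Step 8 (I2/DMSO cyclisation).** The risks are iodination of the electron-rich ring B and loss of the 5-O-benzyl group to HI at 120 °C. The fallback gives up the flavone and oxidises the chalcone directly. It sets out from 12 and comes back at 16, so steps 8 and 9 both drop out. The Algar–Flynn–Oyamada reaction (30% H2O2, 2 M aq NaOH, MeOH/THF, 0 °C to rt) runs through racemic trans-5,7-bis(benzyloxy)-2-[4-(benzyloxy)-2,5-dimethoxyphenyl]-3-hydroxy-6,8-dimethoxychroman-4-one F7. The excess alkaline peroxide dehydrogenates this to 16. The aurone that 6'-alkoxychalcones can form alongside is removed by chromatography.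

**Step 9 (DMDO oxidation).** The risks are slow epoxidation and competing oxidation of ring B or of benzylic C–H bonds. The fallback replaces electrophilic oxygen transfer with deprotonation, borylation and oxidation. It sets out from 14 and comes back at 16. LiN(iPr)2 (1.2 equiv, THF, −78 °C) removes H-3 to give [5,7-bis(benzyloxy)-2-[4-(benzyloxy)-2,5-dimethoxyphenyl]-6,8-dimethoxy-4-oxo-4H-chromen-3-yl]lithium F8. B(OMe)3 traps it as dimethyl [5,7-bis(benzyloxy)-2-[4-(benzyloxy)-2,5-dimethoxyphenyl]-6,8-dimethoxy-4-oxo-4H-chromen-3-yl]boronate F9. H2O2/AcOH (0 °C to rt) then converts the C–B bond into the 3-OH of 16.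

## Further compounds
F1 | step 6 | 2,4-diacetylphloroglucinol | CC(=O)c1c(O)cc(O)c(C(C)=O)c1O
F2 | step 6 | 1,1'-[2,4,6-tris(benzyloxy)-1,3-phenylene]diethanone | CC(=O)c1c(OCc2ccccc2)cc(OCc2ccccc2)c(C(C)=O)c1OCc1ccccc1
F3 | step 6 | 2,4,6-tris(benzyloxy)-1,3-phenylene diacetate | CC(=O)Oc1c(OCc2ccccc2)cc(OCc2ccccc2)c(OC(C)=O)c1OCc1ccccc1
F4 | step 6 | 2,4,6-tris(benzyloxy)benzene-1,3-diol | Oc1c(OCc2ccccc2)cc(OCc2ccccc2)c(O)c1OCc1ccccc1
F5 | step 6 | 1,3,5-tris(benzyloxy)-2,4-dimethoxybenzene | COc1c(OCc2ccccc2)cc(OCc2ccccc2)c(OC)c1OCc1ccccc1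
F6 | step 6 | 1-[2,4,6-tris(benzyloxy)-3,5-dimethoxyphenyl]ethan-1-one | CC(=O)c1c(OCc2ccccc2)c(OC)c(OCc2ccccc2)c(OC)c1OCc1ccccc1
F7 | step 8 | racemic trans-5,7-bis(benzyloxy)-2-[4-(benzyloxy)-2,5-dimethoxyphenyl]-3-hydroxy-6,8-dimethoxychroman-4-one ((2R,3R) enantiomer drawn) | COc1cc([C@@H]2[C@@H](O)C(=O)c3c(OCc4ccccc4)c(OC)c(OCc4ccccc4)c(OC)c3O2)c(OC)cc1OCc1ccccc1
F8 | step 9 | [5,7-bis(benzyloxy)-2-[4-(benzyloxy)-2,5-dimethoxyphenyl]-6,8-dimethoxy-4-oxo-4H-chromen-3-yl]lithium | COc1cc(-c2oc3c(OC)c(OCc4ccccc4)c(OC)c(OCc4ccccc4)c3c(=O)c2[Li])c(OC)cc1OCc1ccccc1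
F9 | step 9 | dimethyl [5,7-bis(benzyloxy)-2-[4-(benzyloxy)-2,5-dimethoxyphenyl]-6,8-dimethoxy-4-oxo-4H-chromen-3-yl]boronate | COc1cc(-c2oc3c(OC)c(OCc4ccccc4)c(OC)c(OCc4ccccc4)c3c(=O)c2B(OC)OC)c(OC)cc1OCc1ccccc1
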